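The readings are calculated for substances that don't exist, noise included.

Two questions were open when I handed over this row of flasks; they stand below with the flasks and the earlier runs.

| flask | Q | L | remark | time |
|---|---|---|---|---|
| larch | 0.050 M (fed, over 2.5 min) | 0.014 mol% | run made earlier; the fed solution adds 0.50 times the starting volume |  |
| alder | 0.050 M (fed, over 2.5 min) | 0.022 mol% | run made earlier; the fed solution adds 0.50 times the starting volume |  |
| south-east | 0.050 M (fed, over 2.5 min) | 0.01 mol% | the fed solution adds 0.50 times the starting volume | 20 min |
| east | 0.050 M (fed, over 5.0 min) | 0.01 mol% | the fed solution adds 0.50 times the starting volume | 20 min |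
| west | 0.050 M (fed, over 10 min) | 0.01 mol% | the fed solution adds 0.50 times the starting volume | 20 min |
| south-west | 0.050 M (fed, over 20 min) | 0.01 mol% | the fed solution adds 0.50 times the starting volume | 20 min |

| run | time / min | Z / % |
|---|---|---|
| larch | 1.33 | 8.1 |
| larch | 2.00 | 18.7 |
| larch | 4.00 | 45.5 |
| larch | 6.00 | 57.4 |
| larch | 10.0 | 55.1 |
| larch | 15.0 | 44.9 |
| alder | 1.33 | 12.4 |
| alder | 2.00 | 25.1 |
| alder | 4.00 | 54.0 |
| alder | 6.00 | 55.5 |
| alder | 10.0 | 44.8 |
| alder | 15.0 | 30.7 |

(readings scatter by 0.5 percentage points)

1. amount of Z at the end, in percent of the Q charged for south-east, east, west, south-west, in this order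
2. the course of these numbers from the first flask to the last (falls, then rises / rises all the way / hardly changes / falls all the way / rises, then falls)

- charges are per starting volume, the dose included; the dosed solution carries all of it
- candidate steps: L + Z -> L + G; Q + L -> Z + L
- percentages count the whole charge, also what has not yet gone in
- "hardly changes" means that all values lie within two and a half points (for a concentration: within two and a half percent of the largest)

In each flask Q ran in from the feed, L turned it into Z, and L turned Z further into G, so Z rose and then fell, as in larch and alder. L took part in both steps, so I expected a change of loading to shrink both time constants of this chain in one ratio and to leave the path of Z the same, run at another speed, provided the feed was stretched in that ratio too.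

So I carried one number, 0.455 for east against alder: the pace ratio, one flask's loading divided by another's. It is a ratio of rates, so time has dropped out of it, and a flask's minutes multiplied by it become matched minutes in the earlier run (normalised time, in the trade). The earlier runs could test this only roughly, since both feeds took 2.5 min and so were not matched. Larch at 6.00 min matched 3.82 min of alder and read 57.4 %, more than alder's 54.0 % at 4.00 min, so the match failed there. Larch at 15.0 min matched 9.55 min of alder and read 44.9 %, against 46.0 % between alder's readings, a gap of 1.1 percentage points.

East's feed of 5.0 min was twice alder's 2.5 min, at 0.455 of alder's loading, and the product of these two ratios was 0.910, so the two feeds were nearly matched and I read east off alder. Its end at 20 min matched 9.09 min, between alder's readings of 55.5 % and 44.8 %, which gave an estimate of 47.2 % of Z. My note to the next person said to expect that much and to add no L, because the matched time already lay later than 6.00 min, and alder's Z fell after that reading.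

The forecast gave 45.3 %, 47 %, 50.5 % and 44.8 %, a course that rises, then falls, on the ground that “Longer dosing first saves Z from overcooking”.

The flasks ended at 45.6 %, 47.3 %, 50.6 % and 46.6 %, a course that rises, then falls.

    L + Z → L + G (k = 13700 M⁻¹ min⁻¹)
    Q + L → Z + L, rate k2*[Q]^2.5*[L]/(1 + ([Q]/Kh2)^2.5) (18.0 mM, k = 7.58 × 10⁵ M⁻²·⁵ s⁻¹)

East held 47.3 % of Z at 20.0 min, beside 13.9 % of Q and 38.7 % of G. Against larch the pace ratio of south-east was 0.714, so its 20 min matched 14.3 min of larch, where the readings give 46.4 %, though the two feeds both took 2.5 min and so were not matched, and south-east ended at 45.6 %.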